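## Retrosynthetic overview

1. Alpinnanin C is cut at the ring A C3′–C3 bond: cardamonin plus an alkenyl-extended para-quinone methide, joined by a catalyst-controlled Friedel–Crafts alkylation (sets C3, last step).
2. The quinone methide precursor, a 1-(4-hydroxyphenyl)allylic alcohol, comes from an aryl Grignard reagent and (2E,5S)-5-hydroxy-7-phenylhept-2-enal; the C1 configuration is irrelevant because it is erased.
3. The enal comes from (S)-1-phenylhex-5-en-3-ol and crotonaldehyde by cross-metathesis.
4. The (S)-homoallylic alcohol comes from 3-phenylpropanal and an allylboronate under chiral phosphoric acid catalysis (sets C5, the first stereocentre).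
5. No ring is formed; all three benzene rings arrive with the starting materials.

Assumption: the sense of induction of (R)-TRIP in step 1 follows the model given there; if it proves opposite, (S)-TRIP is used in that step with nothing else changed. The TRIP enantiomer in step 4 is the one that gives the configuration drawn.

(R)-TRIP = (R)-3,3′-bis(2,4,6-triisopropylphenyl)-1,1′-binaphthyl-2,2′-diyl hydrogen phosphate.

## Route

**Step 1**
Reactants: 1 3-phenylpropanal; 2 allylboronic acid pinacol ester
Product: 4 (S)-1-phenylhex-5-en-3-ol, via homoallyl pinacol borate 3 (not isolated)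
Conditions: 2 (1.2 equiv), (R)-TRIP (5 mol %), 4 Å molecular sieves, toluene, −30 °C; then H2O work-up
Reagents that add atoms: none
Why: Chiral phosphoric acid-catalysed allylboration through a closed chair transition state in which the acid activates the boronate oxygen and holds the formyl group, so the allyl group adds to the Re face of the aldehyde and sets C5 as (S).

**Step 2**
Reactants: 4 (S)-1-phenylhex-5-en-3-ol; 5 (E)-but-2-enal (crotonaldehyde)
Product: 6 (2E,5S)-5-hydroxy-7-phenylhept-2-enal
Conditions: 5 (5 equiv), second-generation Hoveyda–Grubbs catalyst RuCl2(H2IMes)(=CH-C6H4-2-OiPr) (3 mol %), CH2Cl2, 40 °C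
Reagents that add atoms: none
Why: Olefin cross-metathesis of a terminal homoallylic alcohol with an electron-poor partner gives the E-enal under thermodynamic control with loss of propene, and the carbinol centre is not touched.

**Step 3**
Reactants: 6 (2E,5S)-5-hydroxy-7-phenylhept-2-enal; 7 (4-bromophenoxy)trimethylsilane
Product: 10 (2E,5S)-1-(4-hydroxyphenyl)-7-phenylhept-2-ene-1,5-diol (both C1 epimers), via aryl Grignard reagent 8 (not isolated), via aryl silyl ether diol 9 (not isolated)
Conditions: 7 (2.4 equiv), Mg, THF, 45 °C; then 6, THF, −78 to −20 °C; H2O; then K2CO3 (cat.), MeOH, 0 °C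
Reagents that add atoms: none
Why: Grignard 1,2-addition to the enal (the first equivalent is spent on the C5 hydroxyl) followed by mild methanolysis of the aryl silyl ether; the C1 carbinol is deliberately formed as both epimers because step 4 erases it.

**Step 4**
Reactants: 10 (2E,5S)-1-(4-hydroxyphenyl)-7-phenylhept-2-ene-1,5-diol; 11 cardamonin
Product: 13 alpinnanin C, via vinylogous para-quinone methide 12 (not isolated)
Conditions: 11 (2 equiv), TRIP (10 mol %, the enantiomer that furnishes 13), 5 Å molecular sieves, CH2Cl2, −20 to 0 °C, slow addition of 10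
Reagents that add atoms: none
Why: Proposed new method: the acid dehydrates the doubly activated C1 carbinol of 10 (both epimers) to the hydrogen-bonded vinylogous para-quinone methide 12, and C3′ of cardamonin (the carbon between the two hydroxyls, the most nucleophilic site of a chelated 2,4-dihydroxyaryl ketone) adds to the alkyl-substituted terminus C3 rather than to benzylic C1 because only that path keeps the E-styrene conjugation, while the phosphate, bound to the 4′-OH of the nucleophile and to the C5–OH or quinone methide oxygen of the electrophile, directs attack to the Re face of C3 and sets (3R) under catalyst control in a stereoconvergent Friedel–Crafts alkylation; the closest known reaction type is the chiral phosphoric acid-catalysed 1,6- and 1,8-addition of phenols, naphthols and indoles to para-quinone methides made in situ from para-hydroxybenzyl or propargylic alcohols, which has not been shown for an alkenyl-extended para-quinone methide attacked at its remote sp2 terminus by an acylphloroglucinol C–H.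

## Compound list

1 | 3-phenylpropanal | O=CCCc1ccccc1 | starting material
2 | allylboronic acid pinacol ester (2-allyl-4,4,5,5-tetramethyl-1,3,2-dioxaborolane) | C=CCB1OC(C)(C)C(C)(C)O1 | starting material
3 | 4,4,5,5-tetramethyl-2-{[(3S)-1-phenylhex-5-en-3-yl]oxy}-1,3,2-dioxaborolane | C=CC[C@@H](OB1OC(C)(C)C(C)(C)O1)CCc1ccccc1 | intermediate
4 | (S)-1-phenylhex-5-en-3-ol | C=CC[C@@H](O)CCc1ccccc1 | intermediate
5 | (E)-but-2-enal (crotonaldehyde) | C/C=C/C=O | starting material
6 | (2E,5S)-5-hydroxy-7-phenylhept-2-enal | O=C/C=C/C[C@@H](O)CCc1ccccc1 | intermediate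
7 | (4-bromophenoxy)trimethylsilane | C[Si](C)(C)Oc1ccc(Br)cc1 | starting material
8 | [4-(trimethylsilyloxy)phenyl]magnesium bromide | C[Si](C)(C)Oc1ccc([Mg]Br)cc1 | intermediate
9 | (2E,5S)-7-phenyl-1-[4-(trimethylsilyloxy)phenyl]hept-2-ene-1,5-diol (both C1 epimers) | C[Si](C)(C)Oc1ccc(C(O)/C=C/C[C@@H](O)CCc2ccccc2)cc1 | intermediate
10 | (2E,5S)-1-(4-hydroxyphenyl)-7-phenylhept-2-ene-1,5-diol (both C1 epimers) | Oc1ccc(C(O)/C=C/C[C@@H](O)CCc2ccccc2)cc1 | intermediate
11 | cardamonin, (E)-1-(2,4-dihydroxy-6-methoxyphenyl)-3-phenylprop-2-en-1-one | COc1cc(O)cc(O)c1C(=O)/C=C/c1ccccc1 | starting material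
12 | 4-[(2E,5S)-5-hydroxy-7-phenylhept-2-en-1-ylidene]cyclohexa-2,5-dien-1-one | O=C1C=CC(=C/C=C/C[C@@H](O)CCc2ccccc2)C=C1 | intermediate
13 | alpinnanin C, (E)-1-{2,4-dihydroxy-3-[(1E,3R,5S)-5-hydroxy-1-(4-hydroxyphenyl)-7-phenylhept-1-en-3-yl]-6-methoxyphenyl}-3-phenylprop-2-en-1-one | COc1cc(O)c([C@@H](/C=C/c2ccc(O)cc2)C[C@@H](O)CCc2ccccc2)c(O)c1C(=O)/C=C/c1ccccc1 | target

## Step count and risks

Total steps: 4. Longest linear sequence: 4 steps (1 → 4 → 6 → 10 → 13).

**Step 4 (the proposed new step).** The main risks are:
- alkylation at C5′ or at oxygen instead of C3′;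
- attack at benzylic C1 of the cation;
- a mismatched pairing of the catalyst with the C5 centre;
- acid-induced closure of 13 onto its 4-hydroxystyrene by the C5–OH or a ring A hydroxyl.

The E-alkene of 12 rules out internal trapping by the C5–OH during the coupling itself. The fallback uses known chemistry, sets out from 10 and 11 and comes back at 13. It is a Lewis-acid Friedel–Crafts allylation of the acylphloroglucinol with the allylic alcohol (BF3·OEt2, dioxane, 20 °C) run without a chiral catalyst. It gives 13 together with its C3 epimer, (E)-1-{2,4-dihydroxy-3-[(1E,3S,5S)-5-hydroxy-1-(4-hydroxyphenyl)-7-phenylhept-1-en-3-yl]-6-methoxyphenyl}-3-phenylprop-2-en-1-one F1. The two are diastereomers because C5 is fixed, and are separated by preparative HPLC.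

**Step 3.** Triol 10 ionises very easily and may not survive silica or storage, and 1,4-addition to the enal is possible. The fallback sets out from 4 and comes back at 12. Wacker oxidation of 4 (PdCl2, CuCl, O2, DMF/H2O) gives (S)-4-hydroxy-6-phenylhexan-2-one F2. Claisen–Schmidt condensation at its methyl group with 4-hydroxybenzaldehyde (pyrrolidine, AcOH, THF) gives (1E,5S)-5-hydroxy-1-(4-hydroxyphenyl)-7-phenylhept-1-en-3-one F3. Luche reduction (NaBH4, CeCl3·7H2O, MeOH, −40 °C) gives (1E,5S)-1-(4-hydroxyphenyl)-7-phenylhept-1-ene-3,5-diol F4 as both C3 epimers. F4 is a cinnamyl-type alcohol that is easier to handle, and it loses water under the conditions of step 4 to give the same 12. The condensation on a free β-hydroxy ketone is itself uncertain (dehydration, retro-aldol), so this path is a fallback and not the main route.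

**Step 1.** Unbranched aliphatic aldehydes can give lower enantiomeric excess in the phosphoric acid allylboration, and every later diastereomer ratio depends on it. The fallback sets out from 1 and comes back at 4. It is an iridium-catalysed transfer-hydrogenative carbonyl allylation with allyl acetate ([Ir(cod)Cl]2, BINAP, 3-nitrobenzoic acid, Cs2CO3, i-PrOH, THF, 100 °C). The BINAP enantiomer is chosen to give (S)-4 and checked by Mosher ester analysis. This fallback makes no new compound (F0).

## Further compounds

F1 | step 4 | (E)-1-{2,4-dihydroxy-3-[(1E,3S,5S)-5-hydroxy-1-(4-hydroxyphenyl)-7-phenylhept-1-en-3-yl]-6-methoxyphenyl}-3-phenylprop-2-en-1-one | COc1cc(O)c([C@H](/C=C/c2ccc(O)cc2)C[C@@H](O)CCc2ccccc2)c(O)c1C(=O)/C=C/c1ccccc1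
F2 | step 3 | (S)-4-hydroxy-6-phenylhexan-2-one | CC(=O)C[C@@H](O)CCc1ccccc1
F3 | step 3 | (1E,5S)-5-hydroxy-1-(4-hydroxyphenyl)-7-phenylhept-1-en-3-one | O=C(/C=C/c1ccc(O)cc1)C[C@@H](O)CCc1ccccc1
F4 | step 3 | (1E,5S)-1-(4-hydroxyphenyl)-7-phenylhept-1-ene-3,5-diol (both C3 epimers) | OC(/C=C/c1ccc(O)cc1)C[C@@H](O)CCc1ccccc1
F0 | step 1 | none | none
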